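Ring B of the tetralone (C1 carbonyl, C2 and C3 methyl-bearing, C4 aryl-bearing, C4a/C8a fused to ring A) is disconnected at C4a–C4 and C2–C3. The precursors are a ring A aryl 1,2-dione, whose C2 ketone is the electrophile, and (E)-methylisoeugenol (C3=C4). The chiral Lewis acid [Cu((R,R)-t-Bu-box)](SbF6)2 chelates the dione; Prins attack of the alkene forms C2–C3, and the C4 benzylic cation, stabilised by the dimethoxyphenyl ring C, alkylates ring A at C4a, the carbon para to the C7 oxygen. One operation closes ring B and sets C3 and C4. The temporary C2–O bond is then cleaved with SmI2, and base sets C2 and frees the phenol.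

Key step: step 3

Assumption: silyl ether 1 is taken as a catalogue compound; otherwise it is made from isovanillin with TBSCl and imidazole, which adds one step.
Remark: the sense of induction at C2 is assigned by analogy with additions to chelated pyruvates; if the opposite face is attacked, the (S,S)-ligand is used with no other change.

Step 1
Reactants: 1 3-(tert-butyldimethylsilyloxy)-4-methoxybenzaldehyde
Product: 3 1-[3-(tert-butyldimethylsilyloxy)-4-methoxyphenyl]-1-hydroxypropan-2-one (racemic), via enol ether adduct 2 (not isolated)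
Conditions: ethyl vinyl ether, t-BuLi, THF, −78 to 0 °C; then 1, −78 °C; then 0.5 M aq. HCl, THF, 0 °C
Reagents that add atoms: ethyl vinyl ether C=COCC (used as 1-ethoxyvinyllithium); water O
Why: 1-Ethoxyvinyllithium acts as an acetyl anion equivalent in a 1,2-addition to the aldehyde, and mild acid hydrolysis of the enol ether 2 unmasks the methyl ketone while the aryl silyl ether survives; the carbinol centre is racemic and is removed in step 2.

Step 2
Reactants: 3 1-[3-(tert-butyldimethylsilyloxy)-4-methoxyphenyl]-1-hydroxypropan-2-one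
Product: 4 1-[3-(tert-butyldimethylsilyloxy)-4-methoxyphenyl]propane-1,2-dione
Conditions: Dess–Martin periodinane, NaHCO3, CH2Cl2, 0 °C to rt
Reagents that add atoms: none
Why: Dess–Martin oxidation converts the α-hydroxy ketone (and any acyloin isomer) into the 1,2-dione under neutral conditions that tolerate the silyl ether.

Step 3
Reactants: 4 1-[3-(tert-butyldimethylsilyloxy)-4-methoxyphenyl]propane-1,2-dione; 5 (E)-methylisoeugenol
Product: 7 (2R,3S,4R)-7-(tert-butyldimethylsilyloxy)-4-(3,4-dimethoxyphenyl)-2-hydroxy-6-methoxy-2,3-dimethyl-3,4-dihydronaphthalen-1(2H)-one, via Prins zwitterion 6 (not isolated)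
Conditions: [Cu((R,R)-t-Bu-box)](SbF6)2 (10 mol %), 4 Å MS, CH2Cl2, 0 °C to rt, slow addition of 5 (1.5 equiv)
Reagents that add atoms: none
Why: Proposed new method: the bisoxazoline-ligated divalent copper centre chelates both carbonyl oxygens of 4 and activates the non-conjugated C2 ketone, C3 of alkene 5 adds to its re face (Prins addition, C2–C3) to give the copper alkoxide/benzylic cation 6, and C4 of 6, stabilised by ring C, alkylates ring A at C4a (Friedel–Crafts, C4a–C4) before rearomatisation. The closest known reactions are the [Cu(t-Bu-box)]X2-catalysed enantioselective carbonyl-ene and Mukaiyama aldol additions to pyruvates and 1,2-diketones, arene-terminated Prins cascades, and the SnCl4 rearrangement of aryl cyclopropyl ketones to 4-aryl-1-tetralones, which closes the same bond from the same kind of benzylic cation. Ring B closes by a 6-endo-trig Friedel–Crafts alkylation through a chair-like transition state. C2 is set by the ligand, whose tert-butyl groups should leave the re face open as in pyruvate additions; C3 follows from C2 because the chelated C2 oxygen and the C3 methyl both sit equatorial in the closing chair (the syn topicity of the pyruvate aldols); C4 follows from C3 because the aryl group closes equatorial, trans to the C3 methyl, as prefigured by the E alkene. The step needs C2 over C1 chemoselectivity (C1 is deactivated by conjugation with the para-methoxyaryl ring), C4a over C8 regioselectivity (C4a is para to the silyloxy group and unhindered, the site where veratraldehyde-type rings take electrophiles) and C-alkylation over oxygen capture (the oxetane or the non-enolisable oxocarbenium ion from oxygen capture would be strained or reversible, so the arene is the sink). A C3 epimer, if formed, is a diastereomer of 7 and is removed at this stage, so the enantiopurity of the target rests only on the face selectivity at C2.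

Step 4
Reactants: 7 (2R,3S,4R)-7-(tert-butyldimethylsilyloxy)-4-(3,4-dimethoxyphenyl)-2-hydroxy-6-methoxy-2,3-dimethyl-3,4-dihydronaphthalen-1(2H)-one
Product: 9 epischisandrone [(2R,3S,4R)-4-(3,4-dimethoxyphenyl)-7-hydroxy-6-methoxy-2,3-dimethyl-3,4-dihydronaphthalen-1(2H)-one], via silyl ether ketone 8 (not isolated)
Conditions: SmI2 (2.5 equiv), THF–MeOH, −78 °C; then K2CO3, MeOH, rt, same flask
Reagents that add atoms: none
Why: Electron transfer from SmI2 to the aryl ketone gives a ketyl that expels the α-hydroxide (reductive cleavage of an α-oxygenated ketone) and the samarium enolate is protonated to 8, after which K2CO3 in MeOH cleaves the phenolic silyl ether and equilibrates the enolisable C2 to the all-equatorial (2R) isomer, C3 and C4 being non-enolisable and untouched.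

Compound list
1 | 3-(tert-butyldimethylsilyloxy)-4-methoxybenzaldehyde | COc1ccc(C=O)cc1O[Si](C)(C)C(C)(C)C | starting material
2 | 1-[3-(tert-butyldimethylsilyloxy)-4-methoxyphenyl]-2-ethoxyprop-2-en-1-ol (racemic) | CCOC(=C)C(O)c1ccc(OC)c(O[Si](C)(C)C(C)(C)C)c1 | intermediate
3 | 1-[3-(tert-butyldimethylsilyloxy)-4-methoxyphenyl]-1-hydroxypropan-2-one (racemic) | CC(=O)C(O)c1ccc(OC)c(O[Si](C)(C)C(C)(C)C)c1 | intermediate
4 | 1-[3-(tert-butyldimethylsilyloxy)-4-methoxyphenyl]propane-1,2-dione | CC(=O)C(=O)c1ccc(OC)c(O[Si](C)(C)C(C)(C)C)c1 | intermediate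
5 | (E)-methylisoeugenol, 1,2-dimethoxy-4-[(E)-prop-1-enyl]benzene | COc1ccc(/C=C/C)cc1OC | starting material
6 | Prins zwitterion, copper-bound (2R,3S)-alkoxide with a benzylic cation at C4 | COc1ccc(cc1O[Si](C)(C)C(C)(C)C)C(=O)[C@](C)([O-])[C@@H](C)[CH+]c1ccc(OC)c(OC)c1 | intermediate
7 | (2R,3S,4R)-7-(tert-butyldimethylsilyloxy)-4-(3,4-dimethoxyphenyl)-2-hydroxy-6-methoxy-2,3-dimethyl-3,4-dihydronaphthalen-1(2H)-one | COc1cc2c(cc1O[Si](C)(C)C(C)(C)C)C(=O)[C@](C)(O)[C@@H](C)[C@@H]2c1ccc(OC)c(OC)c1 | intermediate
8 | (3S,4R)-7-(tert-butyldimethylsilyloxy)-4-(3,4-dimethoxyphenyl)-6-methoxy-2,3-dimethyl-3,4-dihydronaphthalen-1(2H)-one, mixture of C2 epimers | COc1cc2c(cc1O[Si](C)(C)C(C)(C)C)C(=O)C(C)[C@@H](C)[C@@H]2c1ccc(OC)c(OC)c1 | intermediate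
9 | epischisandrone, (2R,3S,4R)-4-(3,4-dimethoxyphenyl)-7-hydroxy-6-methoxy-2,3-dimethyl-3,4-dihydronaphthalen-1(2H)-one | COc1cc2c(cc1O)C(=O)[C@H](C)[C@@H](C)[C@@H]2c1ccc(OC)c(OC)c1 | target

Total step count: 4
Longest linear sequence: 4 steps (1 to 3 to 4 to 7 to 9)

Steps most likely to fail

Step 3. Alkene 5 may oligomerise under adventitious protic acid or by attack on cation 6. Cation 6 may lose the C3 proton instead of closing ring B. Reversible Prins addition may erode the face selectivity at C2. The fallback uses known chemistry, sets out from 4 and comes back at 7. A Mukaiyama aldol addition of (Z)-1-(ethylthio)-1-(trimethylsilyloxy)prop-1-ene to the C2 ketone of 4 with [Cu((R,R)-t-Bu-box)](OTf)2 in THF at −78 °C, a documented syn-selective and enantioselective reaction of 1,2-diketones, should give S-ethyl (2R,3R)-4-[3-(tert-butyldimethylsilyloxy)-4-methoxyphenyl]-2,3-dimethyl-4-oxo-3-(trimethylsilyloxy)butanethioate F1, with the tertiary silyl ether kept. Fukuyama reduction (Et3SiH, Pd/C, acetone) should give (2R,3R)-4-[3-(tert-butyldimethylsilyloxy)-4-methoxyphenyl]-2,3-dimethyl-4-oxo-3-(trimethylsilyloxy)butanal F2. 3,4-Dimethoxyphenylmagnesium bromide at −78 °C should add to the aldehyde and not to the hindered ketone, giving (2R,3S)-1-[3-(tert-butyldimethylsilyloxy)-4-methoxyphenyl]-4-(3,4-dimethoxyphenyl)-4-hydroxy-2,3-dimethyl-2-(trimethylsilyloxy)butan-1-one F3 as a mixture at the carbinol carbon. BF3·OEt2 in CH2Cl2 ionises that carbinol, closes ring B by the same Friedel–Crafts alkylation and removes the trimethylsilyl group to give 7.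

Step 4. The aryl ketone may be over-reduced to the carbinol, the ketyl may undergo pinacol coupling, or the tertiary hydroxide may be expelled too slowly. The fallback sets out from 7 and comes back at 8. Acetylation (Ac2O, Sc(OTf)3 cat., MeCN) should give (2R,3S,4R)-7-(tert-butyldimethylsilyloxy)-4-(3,4-dimethoxyphenyl)-6-methoxy-2,3-dimethyl-1-oxo-1,2,3,4-tetrahydronaphthalen-2-yl acetate F4. Zinc dust in AcOH then cleaves the activated α-acetoxy ketone to 8, which is treated with K2CO3 in MeOH as in step 4 to give 9.

Step 1. Metalation of ethyl vinyl ether may be incomplete, so that t-BuLi adds to the aldehyde. During hydrolysis of 2 the silyl ether may be lost or the α-hydroxy ketone may self-condense. The fallback sets out from 1 and comes back at 4, so step 2 is not needed. EtMgBr in THF at 0 °C should give 1-[3-(tert-butyldimethylsilyloxy)-4-methoxyphenyl]propan-1-ol F5. MnO2 in CH2Cl2 should give 1-[3-(tert-butyldimethylsilyloxy)-4-methoxyphenyl]propan-1-one F6. Riley oxidation with SeO2 in aqueous dioxane at 90 °C should give dione 4.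

Further compounds
F1 | step 3 | S-ethyl (2R,3R)-4-[3-(tert-butyldimethylsilyloxy)-4-methoxyphenyl]-2,3-dimethyl-4-oxo-3-(trimethylsilyloxy)butanethioate | COc1ccc(cc1O[Si](C)(C)C(C)(C)C)C(=O)[C@](C)(O[Si](C)(C)C)[C@@H](C)C(=O)SCC
F2 | step 3 | (2R,3R)-4-[3-(tert-butyldimethylsilyloxy)-4-methoxyphenyl]-2,3-dimethyl-4-oxo-3-(trimethylsilyloxy)butanal | COc1ccc(cc1O[Si](C)(C)C(C)(C)C)C(=O)[C@](C)(O[Si](C)(C)C)[C@@H](C)C=O
F3 | step 3 | (2R,3S)-1-[3-(tert-butyldimethylsilyloxy)-4-methoxyphenyl]-4-(3,4-dimethoxyphenyl)-4-hydroxy-2,3-dimethyl-2-(trimethylsilyloxy)butan-1-one (C4 epimers) | COc1ccc(cc1O[Si](C)(C)C(C)(C)C)C(=O)[C@](C)(O[Si](C)(C)C)[C@@H](C)C(O)c1ccc(OC)c(OC)c1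
F4 | step 4 | (2R,3S,4R)-7-(tert-butyldimethylsilyloxy)-4-(3,4-dimethoxyphenyl)-6-methoxy-2,3-dimethyl-1-oxo-1,2,3,4-tetrahydronaphthalen-2-yl acetate | COc1cc2c(cc1O[Si](C)(C)C(C)(C)C)C(=O)[C@](C)(OC(C)=O)[C@@H](C)[C@@H]2c1ccc(OC)c(OC)c1
F5 | step 1 | 1-[3-(tert-butyldimethylsilyloxy)-4-methoxyphenyl]propan-1-ol (racemic) | CCC(O)c1ccc(OC)c(O[Si](C)(C)C(C)(C)C)c1
F6 | step 1 | 1-[3-(tert-butyldimethylsilyloxy)-4-methoxyphenyl]propan-1-one | CCC(=O)c1ccc(OC)c(O[Si](C)(C)C(C)(C)C)c1
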